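**Plan**
- Retrosynthesis (side chain numbered C1' at the ring to C15' at the methyl): the two ring O–H groups are masked as TIPS ethers and the Z-C8'=C9' alkene as the C8'≡C9' alkyne. The chain is cut at the sp3–sp3 bond C5'–C6', then the halves at C7'–C8' (vinyl–alkyne) and at ring C5–C1' (aryl–alkyl).
- Enabling feature: C6'H2–C7'H2 lies between the saturated C1'–C5' tether and the C8'=C9' unsaturation. One oxidation level up it is a vinyl group on the C8'≡C9' alkyne (a 1,3-enyne), whose terminal carbon C6' takes boron on anti-Markovnikov hydroboration. The benzene-1,3-diol ring is a remote spectator.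
- Forward: Sonogashira coupling of (R)-oct-1-yn-3-ol with vinyl bromide gives the C6'–C15' enynol. 5-Bromoresorcinol is bis-silylated and joined to 5-bromopent-1-ene (B-alkyl Suzuki) to give the aryl C1'–C5' bromide. One-pot hydroboration/alkyl–alkyl Suzuki coupling joins the halves at C5'–C6'; acetylation, Lindlar semi-hydrogenation and fluoride desilylation finish the route.
- Stereochemistry: C10' (R) is bought with (R)-oct-1-yn-3-ol and no step breaks a bond at this carbon (acetylation occurs at oxygen, with retention). The 8'Z geometry comes from syn addition of H2 to the alkyne on Lindlar palladium.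

Key step: step 4

Remark: the carbinol carbon of the target is R (O > alkenyl > pentyl), the same spatial arrangement as in (R)-oct-1-yn-3-ol (O > alkynyl > pentyl). Compounds 1, 2, 4, 6 and 7 are taken as commercial.

Step 1
Reactants: 1 (R)-oct-1-yn-3-ol; 2 vinyl bromide (bromoethene)
Product: 3 (R)-dec-1-en-3-yn-5-ol
Conditions: PdCl2(PPh3)2 (2 mol%), CuI (4 mol%), i-Pr2NH, THF (degassed), 0 °C to rt
Reagents that add atoms: none
Why: Sonogashira coupling (Pd(0) insertion into the vinyl C–Br bond, transmetalation from the copper acetylide of 1) should form the C7'–C8' bond; the free propargylic OH is tolerated and the stereocentre is not involved.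

Step 2
Reactants: 4 5-bromobenzene-1,3-diol
Product: 5 1-bromo-3,5-bis(triisopropylsilyloxy)benzene
Conditions: TIPSCl, imidazole, DMF, rt
Reagents that add atoms: triisopropylsilyl chloride (TIPSCl), CC(C)[Si](Cl)(C(C)C)C(C)C
Why: Imidazole-promoted O-silylation of both phenols should give aryl TIPS ethers that withstand boranes, aqueous phosphate, Pd(0) and H2 and are later removed by fluoride without harm to an alkyl acetate.

Step 3
Reactants: 5 1-bromo-3,5-bis(triisopropylsilyloxy)benzene; 6 5-bromopent-1-ene; 7 9-borabicyclo[3.3.1]nonane (9-BBN)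
Product: 9 1-(5-bromopentyl)-3,5-bis(triisopropylsilyloxy)benzene, via 9-(5-bromopentyl)-9-borabicyclo[3.3.1]nonane 8 (not isolated)
Conditions: 6, 9-BBN, THF, 0 °C to rt; then 5, PdCl2(dppf) (3 mol%), aq. K3PO4, THF/DMF, 50 °C
Reagents that add atoms: none
Why: Anti-Markovnikov hydroboration of the terminal alkene followed by B-alkyl Suzuki–Miyaura coupling should form the ring C5–C1' bond; Pd(dppf) inserts into the aryl C–Br bond but not into the unactivated primary alkyl C–Br bond, which is kept for step 4.

Step 4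
Reactants: 3 (R)-dec-1-en-3-yn-5-ol; 7 9-borabicyclo[3.3.1]nonane (9-BBN); 9 1-(5-bromopentyl)-3,5-bis(triisopropylsilyloxy)benzene
Product: 11 (R)-1-[3,5-bis(triisopropylsilyloxy)phenyl]pentadec-8-yn-10-ol, via C,O-bis(9-BBN) adduct 10 (not isolated)
Conditions: 3, 9-BBN (2.1 equiv per 3), THF, 0 °C to rt; then 9, Pd(OAc)2 (4 mol%), PCy3 (8 mol%), K3PO4·H2O, THF, rt
Reagents that add atoms: none
Why: 9-BBN first caps the hydroxyl of 3 as a B–O borinate (H2 is lost) and then adds syn and anti-Markovnikov across the monosubstituted C6'=C7' vinyl group, boron going to terminal C6', to give 10; Pd(0)/PCy3 then inserts into the primary C5'–Br bond of 9 by an SN2-type oxidative addition, base-activated 10 transfers its primary alkyl group from boron to palladium, and C(sp3)–C(sp3) reductive elimination forms the C5'–C6' bond. The closest known reaction type is the B-alkyl Suzuki–Miyaura alkyl–alkyl coupling of alkyl-9-BBN reagents with primary alkyl bromides bearing β-hydrogens under Pd/trialkylphosphine catalysis, run in one pot after hydroboration. No ring is closed and no stereocentre is formed; C10' is a spectator and keeps its R configuration. The step needs hydroboration of the vinyl group in preference to the conjugated internal alkyne, which the steric demand of 9-BBN (terminal CH2 against an alkyne flanked by the borinate-bearing branched carbon) and the controlled stoichiometry should secure. It also needs reductive elimination to outrun β-hydride elimination and transfer of the primary alkyl group rather than the ring B–C bonds, which the bulky electron-rich PCy3 ligand and the secondary bicyclic B–C bonds should secure; the aqueous phosphate hydrolyses the B–O bond so that the free alcohol 11 is isolated.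

Step 5
Reactants: 11 (R)-1-[3,5-bis(triisopropylsilyloxy)phenyl]pentadec-8-yn-10-ol
Product: 12 (R)-1-[3,5-bis(triisopropylsilyloxy)phenyl]pentadec-8-yn-10-yl acetate
Conditions: Ac2O, pyridine, DMAP (cat.), CH2Cl2, 0 °C to rt
Reagents that add atoms: acetic anhydride, CC(=O)OC(C)=O
Why: DMAP-catalysed acylation of the only free hydroxyl should give the propargylic acetate with retention at C10', since the C–O bond is not broken.

Step 6
Reactants: 12 (R)-1-[3,5-bis(triisopropylsilyloxy)phenyl]pentadec-8-yn-10-yl acetate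
Product: 13 (8Z,10R)-1-[3,5-bis(triisopropylsilyloxy)phenyl]pentadec-8-en-10-yl acetate
Conditions: H2 (1 atm), Lindlar catalyst (Pd/CaCO3, Pb), quinoline, EtOAc, rt, stopped at one equivalent of H2
Reagents that add atoms: none
Why: Lindlar semi-hydrogenation delivers H2 syn to the alkyne on poisoned palladium and should stop at the Z-alkene; aryl silyl ethers and the acetate are inert.

Step 7
Reactants: 13 (8Z,10R)-1-[3,5-bis(triisopropylsilyloxy)phenyl]pentadec-8-en-10-yl acetate
Product: 14 5-[(8Z,10R)-10-acetoxypentadec-8-en-1-yl]benzene-1,3-diol (target)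
Conditions: TBAF, AcOH (1:1), THF, 0 °C
Reagents that add atoms: none
Why: Fluoride-mediated desilylation should cleave the aryl O–Si bonds quickly (phenoxide is a good leaving group from the fluorosilicate), while the acetic acid buffer keeps the medium non-basic so that the secondary allylic acetate is neither cleaved nor transferred to a phenol.

**Compound list**
1 | (R)-oct-1-yn-3-ol | CCCCC[C@H](C#C)O | starting material
2 | vinyl bromide (bromoethene) | C=CBr | starting material
3 | (R)-dec-1-en-3-yn-5-ol | CCCCC[C@H](C#CC=C)O | intermediate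
4 | 5-bromobenzene-1,3-diol | Oc1cc(O)cc(Br)c1 | starting material
5 | 1-bromo-3,5-bis(triisopropylsilyloxy)benzene | Brc1cc(O[Si](C(C)C)(C(C)C)C(C)C)cc(O[Si](C(C)C)(C(C)C)C(C)C)c1 | intermediate
6 | 5-bromopent-1-ene | C=CCCCBr | starting material
7 | 9-borabicyclo[3.3.1]nonane (9-BBN) | B1C2CCCC1CCC2 | starting material
8 | 9-(5-bromopentyl)-9-borabicyclo[3.3.1]nonane (not isolated) | BrCCCCCB1C2CCCC1CCC2 | intermediate
9 | 1-(5-bromopentyl)-3,5-bis(triisopropylsilyloxy)benzene | BrCCCCCc1cc(O[Si](C(C)C)(C(C)C)C(C)C)cc(O[Si](C(C)C)(C(C)C)C(C)C)c1 | intermediate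
10 | C,O-bis(9-BBN) adduct, 9-[(5R)-5-(9-borabicyclo[3.3.1]nonan-9-yloxy)dec-3-yn-1-yl]-9-borabicyclo[3.3.1]nonane (not isolated) | CCCCC[C@H](C#CCCB1C2CCCC1CCC2)OB1C2CCCC1CCC2 | intermediate
11 | (R)-1-[3,5-bis(triisopropylsilyloxy)phenyl]pentadec-8-yn-10-ol | CCCCC[C@H](C#CCCCCCCCc1cc(O[Si](C(C)C)(C(C)C)C(C)C)cc(O[Si](C(C)C)(C(C)C)C(C)C)c1)O | intermediate
12 | (R)-1-[3,5-bis(triisopropylsilyloxy)phenyl]pentadec-8-yn-10-yl acetate | CCCCC[C@H](C#CCCCCCCCc1cc(O[Si](C(C)C)(C(C)C)C(C)C)cc(O[Si](C(C)C)(C(C)C)C(C)C)c1)OC(C)=O | intermediate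
13 | (8Z,10R)-1-[3,5-bis(triisopropylsilyloxy)phenyl]pentadec-8-en-10-yl acetate | CCCCC[C@H](/C=C\CCCCCCCc1cc(O[Si](C(C)C)(C(C)C)C(C)C)cc(O[Si](C(C)C)(C(C)C)C(C)C)c1)OC(C)=O | intermediate
14 | 5-[(8Z,10R)-10-acetoxypentadec-8-en-1-yl]benzene-1,3-diol, i.e. (6R,7Z)-15-(3,5-dihydroxyphenyl)pentadec-7-en-6-yl acetate | CCCCC[C@H](/C=C\CCCCCCCc1cc(O)cc(O)c1)OC(C)=O | target

Total step count: 7. Longest linear sequence: 6 steps (4 → 5 → 9 → 11 → 12 → 13 → 14, steps 2 to 7); the enynol branch joins after one step.

**Steps most likely to fail**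

Step 4. Hydroboration may lose chemoselectivity (boron adding to the conjugated alkyne, or double addition), and β-hydride elimination from the homopropargylic alkylpalladium species may compete with C–C reductive elimination. The fallback sets out from 1 and 9, returns at 11 and reverses the polarity with a copper-catalysed Grignard–tosylate (Kochi) coupling. Silylation of 1 (TBSCl, imidazole, DMF) should give (R)-tert-butyldimethyl(oct-1-yn-3-yloxy)silane F1. Its lithium acetylide (n-BuLi, THF, −78 °C) opens ethylene oxide under BF3·OEt2 activation to give (R)-5-(tert-butyldimethylsilyloxy)dec-3-yn-1-ol F2, which TsCl/pyridine converts into (R)-5-(tert-butyldimethylsilyloxy)dec-3-yn-1-yl 4-methylbenzenesulfonate F3. Bromide 9 and magnesium in THF give {5-[3,5-bis(triisopropylsilyloxy)phenyl]pentyl}magnesium bromide F4. F4 is coupled with F3 under Li2CuCl4 catalysis (THF, −78 to 0 °C) to give (R)-tert-butyl({1-[3,5-bis(triisopropylsilyloxy)phenyl]pentadec-8-yn-10-yl}oxy)dimethylsilane F5. Acid methanolysis of the alkyl TBS ether (CSA, MeOH/CH2Cl2, rt), to which aryl TIPS ethers are inert, returns to 11.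

Step 3. The primary bromide of the bromoalkylborate may be displaced intramolecularly or hydrolysed under the basic coupling conditions, and the aryl silyl ethers may be partly cleaved by warm aqueous phosphate. The fallback sets out from 5, returns at 9 and avoids any bromoalkylborane. Sonogashira coupling of 5 with pent-4-yn-1-ol (PdCl2(PPh3)2, CuI, Et3N, 60 °C) should give 5-[3,5-bis(triisopropylsilyloxy)phenyl]pent-4-yn-1-ol F6. Full hydrogenation (H2, Pd/C, EtOAc) gives 5-[3,5-bis(triisopropylsilyloxy)phenyl]pentan-1-ol F7, and Appel bromination (CBr4, PPh3, CH2Cl2, 0 °C) gives 9.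

Step 6. Over-reduction to the saturated chain, Z-to-E isomerisation or hydrogenolysis of the allylic C–O bond may occur on palladium. The fallback sets out from 3 (with 9), returns at 13 and sets the Z-alkene before fragment union without catalytic hydrogenation. Boland reduction of 3 (Zn(Cu/Ag), MeOH/H2O, rt), which acts only on the conjugation-activated alkyne, should give (3Z,5R)-deca-1,3-dien-5-ol F8. 9-BBN (2.1 equiv, THF) adds to the terminal vinyl group only to give 9-[(3Z,5R)-5-(9-borabicyclo[3.3.1]nonan-9-yloxy)dec-3-en-1-yl]-9-borabicyclo[3.3.1]nonane F9, which is not isolated. F9 is coupled with 9 under the conditions of step 4 to give (8Z,10R)-1-[3,5-bis(triisopropylsilyloxy)phenyl]pentadec-8-en-10-ol F10, and acetylation (Ac2O, pyridine, DMAP) gives 13.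

Further compounds
F1 | step 4 | (R)-tert-butyldimethyl(oct-1-yn-3-yloxy)silane | CCCCC[C@H](C#C)O[Si](C)(C)C(C)(C)C
F2 | step 4 | (R)-5-(tert-butyldimethylsilyloxy)dec-3-yn-1-ol | CCCCC[C@H](C#CCCO)O[Si](C)(C)C(C)(C)C
F3 | step 4 | (R)-5-(tert-butyldimethylsilyloxy)dec-3-yn-1-yl 4-methylbenzenesulfonate | CCCCC[C@H](C#CCCOS(=O)(=O)c1ccc(C)cc1)O[Si](C)(C)C(C)(C)C
F4 | step 4 | {5-[3,5-bis(triisopropylsilyloxy)phenyl]pentyl}magnesium bromide | Br[Mg]CCCCCc1cc(O[Si](C(C)C)(C(C)C)C(C)C)cc(O[Si](C(C)C)(C(C)C)C(C)C)c1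
F5 | step 4 | (R)-tert-butyl({1-[3,5-bis(triisopropylsilyloxy)phenyl]pentadec-8-yn-10-yl}oxy)dimethylsilane | CCCCC[C@H](C#CCCCCCCCc1cc(O[Si](C(C)C)(C(C)C)C(C)C)cc(O[Si](C(C)C)(C(C)C)C(C)C)c1)O[Si](C)(C)C(C)(C)C
F6 | step 3 | 5-[3,5-bis(triisopropylsilyloxy)phenyl]pent-4-yn-1-ol | OCCCC#Cc1cc(O[Si](C(C)C)(C(C)C)C(C)C)cc(O[Si](C(C)C)(C(C)C)C(C)C)c1
F7 | step 3 | 5-[3,5-bis(triisopropylsilyloxy)phenyl]pentan-1-ol | OCCCCCc1cc(O[Si](C(C)C)(C(C)C)C(C)C)cc(O[Si](C(C)C)(C(C)C)C(C)C)c1
F8 | step 6 | (3Z,5R)-deca-1,3-dien-5-ol | CCCCC[C@H](/C=C\C=C)O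
F9 | step 6 | 9-[(3Z,5R)-5-(9-borabicyclo[3.3.1]nonan-9-yloxy)dec-3-en-1-yl]-9-borabicyclo[3.3.1]nonane | CCCCC[C@H](/C=C\CCB1C2CCCC1CCC2)OB1C2CCCC1CCC2
F10 | step 6 | (8Z,10R)-1-[3,5-bis(triisopropylsilyloxy)phenyl]pentadec-8-en-10-ol | CCCCC[C@H](/C=C\CCCCCCCc1cc(O[Si](C(C)C)(C(C)C)C(C)C)cc(O[Si](C(C)C)(C(C)C)C(C)C)c1)O
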